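Ring B is disconnected at C9–C10 and C5–C6: ring A arrives as a methoxytoluquinone, and C6–C9 with C11–C12 as a 2-silyloxy diene. One Diels–Alder reaction under a chiral titanium Lewis acid makes both bonds, closes ring B and sets the quaternary C10. The step exploits the carbonyl groups that the adduct keeps at C4 and C8: they render C5 and C9 enolizable, so desilylation and base treatment before isolation let both centres relax to the trans-decalin with the equatorial 9β chain. The precursors are quinone 2, whose C4 carbonyl and C3 methoxy group chelate the metal, and (Z)-dienyl silyl ether 9; all later steps are functional-group work and one side-chain coupling.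

Key step: step 7

Numbering: labdane numbering is used for all bicyclic compounds and also for 2 and 9 (ring A = C1–C5 and C10; ring B = C5–C10; C20 on C10; C11–C16 on C9; C17 on C8; C18 and C19 on C4; β = face of C20). In 2, C10 is the methyl-bearing carbon, C5 the neighbouring CH, C4 and C1 the carbonyls next to C5 and C10, C3 the methoxy carbon; in 9, C6 is the CH2 terminus, C8 the silyloxy carbon and C9 the chain-bearing terminus.

Assumption: the (R,R)-configured titanium diolate is taken to leave the Re face of C10 (C1 > C5 > C20) of the chelated quinone open; should the sense prove opposite, the (S,S)-ligand is used and nothing else changes (TADDOL = 2,2-dimethyl-α,α,α′,α′-tetraphenyl-1,3-dioxolane-4,5-dimethanol).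

Remark: 7 is racemic, 16–19, 24 and 25 are E/Z mixtures at the enol ether (17 also at C=N), and 26–28 are C4 epimer mixtures; these elements are left undefined in the SMILES and all disappear later.

Step 1
Reactants: 1 2-methoxy-5-methylphenol
Product: 2 2-methoxy-5-methyl-1,4-benzoquinone
Conditions: (KSO3)2NO (2.2 equiv), KH2PO4, H2O/acetone, 0 °C → rt
Reagents that add atoms: potassium nitrosodisulfonate, [K+].[K+].[O]N(S(=O)(=O)[O-])S(=O)(=O)[O-]
Why: Teuber oxidation, in which the phenoxyl radical is trapped by a second aminoxyl radical at the free position para to the hydroxyl group and loss of imidodisulfonate should give the para-quinone.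

Step 2
Reactants: 3 butane-1,4-diol
Product: 4 4-(tert-butyldiphenylsilyloxy)butan-1-ol
Conditions: TBDPSCl (1 equiv), imidazole (1.1 equiv), 3 (4 equiv), THF, 0 °C → rt
Reagents that add atoms: tert-butyl(chloro)diphenylsilane, CC(C)(C)[Si](Cl)(c1ccccc1)c1ccccc1
Why: Silylation of one hydroxyl group, the excess of the cheap diol keeping the bis-silyl ether low.

Step 3
Reactants: 4 4-(tert-butyldiphenylsilyloxy)butan-1-ol
Product: 5 4-(tert-butyldiphenylsilyloxy)butanal
Conditions: TEMPO (10 mol%), PhI(OAc)2 (1.1 equiv), CH2Cl2, rt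
Reagents that add atoms: none
Why: Oxoammonium-mediated oxidation of the primary alcohol should stop at the aldehyde and leaves the silyl ether alone.

Step 4
Reactants: 5 4-(tert-butyldiphenylsilyloxy)butanal; 6 vinylmagnesium bromide
Product: 7 rac-6-(tert-butyldiphenylsilyloxy)hex-1-en-3-ol
Conditions: CH2=CHMgBr (1.2 equiv), THF, −78 → 0 °C; aq. NH4Cl
Reagents that add atoms: none
Why: Grignard 1,2-addition to the aldehyde, the new carbinol centre being formed racemic and destroyed in step 5.

Step 5
Reactants: 7 rac-6-(tert-butyldiphenylsilyloxy)hex-1-en-3-ol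
Product: 8 6-(tert-butyldiphenylsilyloxy)hex-1-en-3-one
Conditions: Dess–Martin periodinane (1.2 equiv), CH2Cl2, 0 °C → rt
Reagents that add atoms: none
Why: Dess–Martin oxidation of the allylic alcohol should give the vinyl ketone under neutral conditions free of nucleophiles that could add in conjugate fashion.

Step 6
Reactants: 8 6-(tert-butyldiphenylsilyloxy)hex-1-en-3-one
Product: 9 (3Z)-3-(triisopropylsilyloxy)-6-(tert-butyldiphenylsilyloxy)hexa-1,3-diene
Conditions: TIPSOTf (1.2 equiv), Et3N (2 equiv), CH2Cl2, −78 → 0 °C
Reagents that add atoms: triisopropylsilyl trifluoromethanesulfonate, CC(C)[Si](OS(=O)(=O)C(F)(F)F)(C(C)C)C(C)C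
Why: Soft enolization (silyl triflate and amine) toward the only α-CH2 group should give the cross-conjugated silyl enol ether, the (Z)-isomer with the chain trans to the vinyl group being the favoured one.

Step 7
Reactants: 2 2-methoxy-5-methyl-1,4-benzoquinone; 9 (3Z)-3-(triisopropylsilyloxy)-6-(tert-butyldiphenylsilyloxy)hexa-1,3-diene
Product: 12 trans-fused 3-methoxy-10β-methyl-9β-[2-(tert-butyldiphenylsilyloxy)ethyl]-5α-H-decal-2-ene-1,4,8-trione, via cis-fused cycloadduct 10 (not isolated), via cis-fused trione 11 (not isolated)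
Conditions: TiCl2(OiPr)2/(R,R)-TADDOL (0.3 equiv, preformed), 4 Å MS, toluene/CH2Cl2, −78 → −30 °C; then TBAF (1.5 equiv), THF, −40 °C; then K2CO3 (0.5 equiv), MeOH, 0 °C → rt
Reagents that add atoms: none
Why: Tetravalent titanium is held in a five-membered chelate by the C4 carbonyl oxygen and the C3 methoxy oxygen of 2, which lowers the LUMO of the methyl-bearing C5=C10 alkene with its largest coefficient at C10 (β to C4=O), while the silyloxy group of 9 makes C9 its nucleophilic terminus, so that an asynchronous, concerted endo [4+2] cycloaddition forms C9–C10 and C5–C6. The closest known reaction types are Diels–Alder additions of 2-alkoxy-1,4-benzoquinones promoted by chiral titanium diolates, quinone cycloadditions of 2-silyloxy dienes, and the base-induced cis-to-trans isomerization of quinone adducts. Ring B is closed as a six-membered ring by the cycloaddition itself, first as the cis-fused cyclohexene silyl enol ether 10, in which the outward-pointing chain of the (Z)-diene ends up anti to C20. C10 is controlled by the chiral diolate, which screens one face of the chelated quinone so that the diene adds to the Re face of C10, whereas C5 and C9 are controlled thermodynamically: once fluoride has released the C8 ketone (11), carbonate in methanol enolizes C5 (α to C4=O) and C9 (α to C8=O) until the trans ring fusion with the equatorial 9β chain (12) is reached. The step needs orientational selectivity (C9 to C10 and not to C5), secured by the two-point binding that places the Lewis acid on C4=O and by the methoxy group, which turns C1=O into a less activating vinylogous ester carbonyl; it needs site selectivity for C5=C10 over C2=C3, secured by the donor methoxy group on C3; and it needs face selectivity, which rests on the ligand alone. The silyl enol ether is cleaved by fluoride at −40 °C much faster than the primary TBDPS ether, which is kept for later.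

Step 8
Reactants: 12 trans-fused 3-methoxy-2-ene-1,4,8-trione
Product: 13 8,8-ethylenedioxy derivative of 12 (C8 dioxolane, ring A enedione unchanged)
Conditions: Me3SiOCH2CH2OSiMe3 (2 equiv), TMSOTf (5 mol%), CH2Cl2, −78 → −20 °C
Reagents that add atoms: 1,2-bis(trimethylsilyloxy)ethane, C[Si](C)(C)OCCO[Si](C)(C)C
Why: Silyl triflate-catalysed ketalization should occur only at the saturated C8 ketone, because C4 is an enone carbonyl and C1 a vinylogous ester carbonyl, and the ketal blocks further enolization at C9.

Step 9
Reactants: 13 8,8-ethylenedioxy-3-methoxy-2-ene-1,4-dione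
Product: 15 8,8-ethylenedioxy-10β-methyl-9β-[2-(tert-butyldiphenylsilyloxy)ethyl]-5α-H-decalin-1,4-dione, via 3-methoxy-1,4-dione 14 (not isolated)
Conditions: Zn dust (10 equiv), AcOH/THF, rt → 50 °C
Reagents that add atoms: none
Why: Zinc reduction of the ene-1,4-dione saturates C2=C3 and then removes the C3 methoxy group, which is now α to the C4 ketone and β to the C1 ketone, by reductive C–O cleavage (or elimination and renewed reduction), while the electron transfer does not touch C5.

Step 10
Reactants: 15 8,8-ethylenedioxy-decalin-1,4-dione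
Product: 16 4-(methoxymethylene) derivative of 15 (C1 ketone kept; E/Z)
Conditions: MeOCH2PPh3Cl (1.5 equiv), KN(SiMe3)2 (1.4 equiv), THF, 0 °C; then 15, −78 → 0 °C
Reagents that add atoms: (methoxymethyl)triphenylphosphonium chloride, COC[P+](c1ccccc1)(c1ccccc1)c1ccccc1.[Cl-]
Why: Wittig alkenation should take place at the C4 ketone only, since the C1 ketone is neopentyl (next to quaternary C10), and the low temperature limits enolization toward C5.

Step 11
Reactants: 16 4-(methoxymethylene) C1 ketone
Product: 18 2-[8,8-ethylenedioxy-4-(methoxymethylene)-10β-methyl-5α-H-decalin-9β-yl]ethanol, via C1 hydrazone 17 (not isolated)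
Conditions: N2H4·H2O (10 equiv), KOH (10 equiv), diethylene glycol, 130 °C; then 200 °C
Reagents that add atoms: none
Why: Wolff–Kishner reduction removes the C1 carbonyl group, as is usual for decalones with the ketone next to an angular methyl group, the enol ether and the ketal being stable to base, and the hot hydroxide should cleave the silyl ether in the same operation to free the C12 hydroxyl group.

Step 12
Reactants: 18 C12 alcohol
Product: 19 9β-(2-iodoethyl)-8,8-ethylenedioxy-4-(methoxymethylene)-10β-methyl-5α-H-decalin
Conditions: PPh3 (1.3 equiv), I2 (1.3 equiv), imidazole (2.5 equiv), CH2Cl2, 0 °C (reagent premixed)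
Reagents that add atoms: iodine, [I][I]
Why: Appel iodination (SN2 displacement of the alkoxyphosphonium ion by iodide) at the unhindered primary carbon, the imidazole buffer keeping the enol ether and the ketal intact.

Step 13
Reactants: 20 but-2-yn-1-ol
Product: 21 tert-butyl(but-2-yn-1-yloxy)dimethylsilane
Conditions: TBSCl (1.1 equiv), imidazole (1.5 equiv), CH2Cl2, rt
Reagents that add atoms: tert-butyl(chloro)dimethylsilane, CC(C)(C)[Si](C)(C)Cl
Why: Routine silylation of the primary alcohol.

Step 14
Reactants: 21 tert-butyl(but-2-yn-1-yloxy)dimethylsilane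
Product: 23 (E)-tert-butyl[(3-iodobut-2-en-1-yl)oxy]dimethylsilane, via alkenylzirconocene chloride 22 (not isolated)
Conditions: Cp2Zr(H)Cl (1.5 equiv), THF, 50 °C; then I2 (1.5 equiv), 0 °C
Reagents that add atoms: iodine, [I][I]
Why: syn-Hydrozirconation, with the excess hydride equilibrating zirconium to the less hindered methyl-bearing carbon, and iodinolysis with retention should give the (E)-iodide in which iodine is trans to the CH2O group.

Step 15
Reactants: 19 C12 iodide; 23 (E)-tert-butyl[(3-iodobut-2-en-1-yl)oxy]dimethylsilane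
Product: 25 9β-[(3E)-5-(tert-butyldimethylsilyloxy)-3-methylpent-3-en-1-yl]-8,8-ethylenedioxy-4-(methoxymethylene)-10β-methyl-5α-H-decalin, via alkylzinc iodide 24 (not isolated)
Conditions: Zn dust (activated, 3 equiv), LiCl, THF, 40 °C; then 23 (1.2 equiv), Pd(dppf)Cl2 (3 mol%), THF, rt → 50 °C
Reagents that add atoms: none
Why: Negishi coupling, in which zinc inserts into the primary C–I bond and the palladium-catalysed sp3–sp2 coupling, which retains alkene geometry, joins C12 to C13 and delivers the (E)-trisubstituted C13=C14 alkene, enol ether and ketal being inert to organozinc reagents.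

Step 16
Reactants: 25 coupled enol ether ketal
Product: 26 15-hydroxy-8-oxo-17,18-dinorlabd-13(E)-en-19-al (C4 epimers; 5α-H, 9β chain, 10β-CH3)
Conditions: 1 M HCl, THF, rt
Reagents that add atoms: water, O
Why: Aqueous acid hydrolyses the enol ether to the C4 aldehyde, the ketal to the C8 ketone and the allylic silyl ether to the C15 alcohol in one operation, at a stage where no acid-sensitive exocyclic alkene is present and where C9, again enolizable, stays in its stable 9β configuration.

Step 17
Reactants: 26 hydroxy keto aldehyde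
Product: 27 15-hydroxy-8-oxo-17,18-dinorlabd-13(E)-en-19-oic acid (C4 epimers)
Conditions: NaClO2 (3 equiv), NaH2PO4, 2-methyl-2-butene (20 equiv), t-BuOH/H2O, 0 °C → rt
Reagents that add atoms: sodium chlorite, [Na+].[O-]Cl=O
Why: Pinnick oxidation converts only the aldehyde into the acid, the alkene scavenger removing hypochlorite before it can attack the trisubstituted alkene.

Step 18
Reactants: 27 hydroxy keto acid
Product: 28 15-hydroxy-18-norlabda-8(17),13(E)-dien-19-oic acid (C4 epimers)
Conditions: Ph3PCH3Br (5 equiv), KOtBu (5 equiv), toluene, 90 °C; then aq. HCl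
Reagents that add atoms: methyltriphenylphosphonium bromide, C[P+](c1ccccc1)(c1ccccc1)c1ccccc1.[Br-]
Why: Wittig methylenation of the hindered C8 ketone with excess ylide, the carboxylate and the alkoxide acting as spectators, should give the exocyclic C8=C17 alkene, and any base-induced equilibration at C9 before alkenation leads to the stable 9β chain.

Step 19
Reactants: 28 C4-unsubstituted hydroxy acid
Product: 30 isocupressic acid [(4S,5R,9S,10R)-15-hydroxylabda-8(17),13(E)-dien-19-oic acid], via trilithium enediolate 29 (not isolated)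
Conditions: LiN(iPr)2 (3.5 equiv), THF, 0 → 40 °C; then MeI (1.1 equiv), −78 → 0 °C; aq. HCl
Reagents that add atoms: iodomethane, CI
Why: α-Deprotonation of the lithium carboxylate gives an exocyclic enediolate that should be C-methylated from the equatorial α face, because the axial C20 methyl group shields the β face in a 1,3-diaxial sense, which sets C4 (4S) with the axial C19 carboxyl and the equatorial C18 methyl group, the lithium alkoxide at C15 being inert to iodomethane at this temperature.

Step 20
Reactants: 30 isocupressic acid; 31 oleic acid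
Product: 32 15-O-oleoyl isocupressic acid (target)
Conditions: 31 (1.2 equiv), DCC (1.2 equiv), DMAP (0.1 equiv), CH2Cl2, 0 °C → rt
Reagents that add atoms: none
Why: Steglich esterification, in which the unhindered oleic acid is activated by the carbodiimide and acylates the primary allylic C15 alcohol, whereas the tertiary, axial C19 acid is too hindered to be activated or to act as an acyl donor, and the (Z)-alkene of the oleoyl chain is not touched.

Compound list
1 | 2-methoxy-5-methylphenol | COc1ccc(C)cc1O | starting material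
2 | 2-methoxy-5-methyl-1,4-benzoquinone | COC1=CC(=O)C(C)=CC1=O | intermediate
3 | butane-1,4-diol | OCCCCO | starting material
4 | 4-(tert-butyldiphenylsilyloxy)butan-1-ol | OCCCCO[Si](c1ccccc1)(c1ccccc1)C(C)(C)C | intermediate
5 | 4-(tert-butyldiphenylsilyloxy)butanal | O=CCCCO[Si](c1ccccc1)(c1ccccc1)C(C)(C)C | intermediate
6 | vinylmagnesium bromide | C=C[Mg]Br | starting material
7 | rac-6-(tert-butyldiphenylsilyloxy)hex-1-en-3-ol | C=CC(O)CCCO[Si](c1ccccc1)(c1ccccc1)C(C)(C)C | intermediate
8 | 6-(tert-butyldiphenylsilyloxy)hex-1-en-3-one | C=CC(=O)CCCO[Si](c1ccccc1)(c1ccccc1)C(C)(C)C | intermediate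
9 | (3Z)-3-(triisopropylsilyloxy)-6-(tert-butyldiphenylsilyloxy)hexa-1,3-diene | C=C/C(O[Si](C(C)C)(C(C)C)C(C)C)=C/CCO[Si](c1ccccc1)(c1ccccc1)C(C)(C)C | intermediate
10 | cis-fused cycloadduct: 3-methoxy-10β-methyl-8-(triisopropylsilyloxy)-9α-[2-(tert-butyldiphenylsilyloxy)ethyl]-5β-H-decal-2,7-diene-1,4-dione (formed in the flask) | CC(C)[Si](C(C)C)(C(C)C)OC1=CC[C@H]2[C@](C)(C(=O)C=C(OC)C2=O)[C@@H]1CCO[Si](c1ccccc1)(c1ccccc1)C(C)(C)C | intermediate
11 | cis-fused trione: 5β-H, 9α-chain isomer of 12 (formed in the flask) | O=C1CC[C@H]2[C@](C)(C(=O)C=C(OC)C2=O)[C@@H]1CCO[Si](c1ccccc1)(c1ccccc1)C(C)(C)C | intermediate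
12 | trans-fused trione: 3-methoxy-10β-methyl-9β-[2-(tert-butyldiphenylsilyloxy)ethyl]-5α-H-decal-2-ene-1,4,8-trione | O=C1CC[C@@H]2[C@](C)(C(=O)C=C(OC)C2=O)[C@H]1CCO[Si](c1ccccc1)(c1ccccc1)C(C)(C)C | intermediate
13 | 8,8-ethylenedioxy derivative of 12 (C8 dioxolane; ring A 3-methoxy-2-ene-1,4-dione) | O1CCOC12CC[C@@H]3[C@](C)(C(=O)C=C(OC)C3=O)[C@H]2CCO[Si](c4ccccc4)(c5ccccc5)C(C)(C)C | intermediate
14 | 8,8-ethylenedioxy-3-methoxy-decalin-1,4-dione (C3 undefined; formed in the flask) | O1CCOC12CC[C@@H]3[C@](C)(C(=O)CC(OC)C3=O)[C@H]2CCO[Si](c4ccccc4)(c5ccccc5)C(C)(C)C | intermediate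
15 | 8,8-ethylenedioxy-10β-methyl-9β-[2-(tert-butyldiphenylsilyloxy)ethyl]-5α-H-decalin-1,4-dione | O1CCOC12CC[C@@H]3[C@](C)(C(=O)CCC3=O)[C@H]2CCO[Si](c4ccccc4)(c5ccccc5)C(C)(C)C | intermediate
16 | 4-(methoxymethylene) derivative of 15 (C1 ketone kept; E/Z) | O1CCOC12CC[C@@H]3[C@](C)(C(=O)CCC3=COC)[C@H]2CCO[Si](c4ccccc4)(c5ccccc5)C(C)(C)C | intermediate
17 | C1 hydrazone of 16 (formed in the flask) | O1CCOC12CC[C@@H]3[C@](C)(C(=NN)CCC3=COC)[C@H]2CCO[Si](c4ccccc4)(c5ccccc5)C(C)(C)C | intermediate
18 | 2-[8,8-ethylenedioxy-4-(methoxymethylene)-10β-methyl-5α-H-decalin-9β-yl]ethanol | O1CCOC12CC[C@@H]3[C@](C)(CCCC3=COC)[C@H]2CCO | intermediate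
19 | 9β-(2-iodoethyl)-8,8-ethylenedioxy-4-(methoxymethylene)-10β-methyl-5α-H-decalin | O1CCOC12CC[C@@H]3[C@](C)(CCCC3=COC)[C@H]2CCI | intermediate
20 | but-2-yn-1-ol | CC#CCO | starting material
21 | tert-butyl(but-2-yn-1-yloxy)dimethylsilane | CC#CCO[Si](C)(C)C(C)(C)C | intermediate
22 | (E)-[4-(tert-butyldimethylsilyloxy)but-2-en-2-yl]zirconocene chloride (formed in the flask) | C/C(=C\CO[Si](C)(C)C(C)(C)C)[Zr](Cl)(C1C=CC=C1)C1C=CC=C1 | intermediate
23 | (E)-tert-butyl[(3-iodobut-2-en-1-yl)oxy]dimethylsilane | C/C(I)=C\CO[Si](C)(C)C(C)(C)C | intermediate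
24 | alkylzinc iodide from 19 (C12–ZnI; formed in the flask) | O1CCOC12CC[C@@H]3[C@](C)(CCCC3=COC)[C@H]2CC[Zn]I | intermediate
25 | 9β-[(3E)-5-(tert-butyldimethylsilyloxy)-3-methylpent-3-en-1-yl]-8,8-ethylenedioxy-4-(methoxymethylene)-10β-methyl-5α-H-decalin | O1CCOC12CC[C@@H]3[C@](C)(CCCC3=COC)[C@H]2CC/C(C)=C/CO[Si](C)(C)C(C)(C)C | intermediate
26 | 15-hydroxy-8-oxo-17,18-dinorlabd-13(E)-en-19-al (C4 epimers) | O=C1CC[C@@H]2[C@](C)(CCCC2C=O)[C@H]1CC/C(C)=C/CO | intermediate
27 | 15-hydroxy-8-oxo-17,18-dinorlabd-13(E)-en-19-oic acid (C4 epimers) | O=C1CC[C@@H]2[C@](C)(CCCC2C(=O)O)[C@H]1CC/C(C)=C/CO | intermediate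
28 | 15-hydroxy-18-norlabda-8(17),13(E)-dien-19-oic acid (C4 epimers) | C=C1CC[C@@H]2[C@](C)(CCCC2C(=O)O)[C@H]1CC/C(C)=C/CO | intermediate
29 | trilithium salt of 28 (C4 enediolate, C15 alkoxide; formed in the flask) | C=C1CC[C@@H]2[C@](C)(CCCC2=C(O[Li])O[Li])[C@H]1CC/C(C)=C/CO[Li] | intermediate
30 | isocupressic acid, (4S,5R,9S,10R)-15-hydroxylabda-8(17),13(E)-dien-19-oic acid | C=C1CC[C@@H]2[C@](C)(CCC[C@]2(C)C(=O)O)[C@H]1CC/C(C)=C/CO | intermediate
31 | oleic acid, (9Z)-octadec-9-enoic acid | CCCCCCCC/C=C\CCCCCCCC(=O)O | starting material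
32 | 15-O-oleoyl isocupressic acid, (4S,5R,9S,10R)-15-[(9Z)-octadec-9-enoyloxy]labda-8(17),13(E)-dien-19-oic acid (CNP0287077.1) | C=C1CC[C@@H]2[C@](C)(CCC[C@]2(C)C(=O)O)[C@H]1CC/C(C)=C/COC(=O)CCCCCCC/C=C\CCCCCCCC | target

Total step count: 20. Longest linear sequence: 17 steps (steps 2–12 and 15–20, from butane-1,4-diol 3 to 32).

Steps most likely to fail

Step 7. What may go wrong: the chelate holds the chiral ligand far from the reacting C5=C10 bond, so discrimination between the two quinone faces may be weak; partial one-point binding at the more basic C1 carbonyl could reverse the orientation (C9 adding to C5); and equilibration at C9 could stop short of the 9β chain. The fallback changes the mode of activation and uses known chemistry. It sets out from diene 9, and the quinone is replaced by its isomer 2-methoxy-6-methyl-1,4-benzoquinone F1 (by the oxidation of step 1 from commercial 3-methoxy-5-methylphenol). In F1 the methoxy-conjugated and therefore more basic carbonyl is C4, which has the C5–H next to it. A cationic oxazaborolidine (from (S)-α,α-diphenylprolinol and o-tolylboroxine, activated with Tf2NH) binds one carbonyl only and is organised by the C5–H···O contact, so it activates exactly the carbonyl whose β-carbon is C10 and should expose the same face of C10. The cycloaddition should give the cis-fused adduct F2; fluoride and methanolic carbonate as in step 7 lead through the cis-fused 2-methoxy trione F3 to the trans-fused 2-methoxy trione F4; ketalization as in step 8 gives the C8 ketal F5; zinc in acetic acid as in step 9, by way of the 2-methoxy-1,4-dione F6, removes the methoxy group wherever it sits and returns to 15.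

Step 11. What may go wrong: hydrazone formation at the neopentyl C1 ketone may be so slow that forcing conditions cause decomposition, or the silyl ether may be lost only in part. The fallback is a radical deoxygenation. It sets out from 16: LiAlH4 in THF at 0 °C reduces the C1 ketone to the C1 alcohol F7; NaH, CS2 and MeI give the S-methyl xanthate F8; Bu3SnH/AIBN in toluene at 110 °C (Barton–McCombie deoxygenation) gives the deoxygenated silyl ether F9; TBAF removes the silyl group and returns to 18.

Step 19. What may go wrong: the enediolate may be methylated from both faces, which would lose control of C4, or deprotonation of the hindered carboxylate may stay incomplete. The fallback uses an ester enolate with late SN2 demethylation. It sets out from 28: Me3SiCHN2 in toluene/methanol gives the methyl ester of 28 F10; LiN(iPr)2 (2.2 equiv) and MeI methylate the ester enolate, the variant with the strongest precedent for equatorial attack in 10-methyl decalins, to give methyl isocupressate F11; lithium propanethiolate in HMPA cleaves the hindered ester by attack at the O-methyl group and returns to 30.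

Further compounds
F1 | step 7 | 2-methoxy-6-methyl-1,4-benzoquinone | COC1=CC(=O)C=C(C)C1=O
F2 | step 7 | cis-fused cycloadduct, 2-methoxy isomer of 10 | CC(C)[Si](C(C)C)(C(C)C)OC1=CC[C@H]2[C@](C)(C(=O)C(OC)=CC2=O)[C@@H]1CCO[Si](c1ccccc1)(c1ccccc1)C(C)(C)C
F3 | step 7 | cis-fused 2-methoxy trione, 2-methoxy isomer of 11 | O=C1CC[C@H]2[C@](C)(C(=O)C(OC)=CC2=O)[C@@H]1CCO[Si](c1ccccc1)(c1ccccc1)C(C)(C)C
F4 | step 7 | trans-fused 2-methoxy trione, 2-methoxy isomer of 12 | O=C1CC[C@@H]2[C@](C)(C(=O)C(OC)=CC2=O)[C@H]1CCO[Si](c1ccccc1)(c1ccccc1)C(C)(C)C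
F5 | step 7 | 8,8-ethylenedioxy derivative of F4 | O1CCOC12CC[C@@H]3[C@](C)(C(=O)C(OC)=CC3=O)[C@H]2CCO[Si](c4ccccc4)(c5ccccc5)C(C)(C)C
F6 | step 7 | 8,8-ethylenedioxy-2-methoxy-decalin-1,4-dione (C2 undefined; formed in the flask) | O1CCOC12CC[C@@H]3[C@](C)(C(=O)C(OC)CC3=O)[C@H]2CCO[Si](c4ccccc4)(c5ccccc5)C(C)(C)C
F7 | step 11 | C1 alcohol from 16 (C1 undefined) | O1CCOC12CC[C@@H]3[C@](C)(C(O)CCC3=COC)[C@H]2CCO[Si](c4ccccc4)(c5ccccc5)C(C)(C)C
F8 | step 11 | C1 S-methyl xanthate of F7 | O1CCOC12CC[C@@H]3[C@](C)(C(OC(=S)SC)CCC3=COC)[C@H]2CCO[Si](c4ccccc4)(c5ccccc5)C(C)(C)C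
F9 | step 11 | tert-butyldiphenylsilyl ether of 18 | O1CCOC12CC[C@@H]3[C@](C)(CCCC3=COC)[C@H]2CCO[Si](c4ccccc4)(c5ccccc5)C(C)(C)C
F10 | step 19 | methyl ester of 28 (C4 epimers) | C=C1CC[C@@H]2[C@](C)(CCCC2C(=O)OC)[C@H]1CC/C(C)=C/CO
F11 | step 19 | methyl isocupressate | C=C1CC[C@@H]2[C@](C)(CCC[C@]2(C)C(=O)OC)[C@H]1CC/C(C)=C/CO
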